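The slowness I can time from these readings is that of substrate meeting partner, so I read it first. In the beta run, 41.3% of the substrate remains at 20.0 min, and the second-order law, with partner falling alongside substrate, gives 0.189 L mol⁻¹ min⁻¹. At the charged [partner], that makes 11.3 min. I call this the partner half-life, the time in which substrate halves if [partner] stays as charged.

| flask | substrate | partner | second reagent | third reagent | remark | time |
|---|---|---|---|---|---|---|
| beta | 0.25 M | 0.325 M | 0.125 M | 0.25 M | run made earlier |  |
| epsilon | 0.25 M | 0.325 M | 0.125 M | 0.50 M | run made earlier |  |
| west | 0.25 M | 0.325 M | 0.125 M | 0.250 M | a single well-mixed tank run continuously and read at steady state, 40 min in it on average |  |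
| east | 0.25 M (fed, over 32.0 min) | 0.325 M | 0.125 M | 0.250 M | a stirred flask in which substrate is dosed at a steady rate over 32.0 min without added volume, worked up at 40 min | 40 min |
| north | 0.25 M | 0.325 M | 0.125 M | 0.250 M | a single well-mixed tank run continuously and read at steady state, 400 min in it on average |  |
| south | 0.25 M | 0.325 M | 0.125 M | 0.250 M | everything together in a closed stirred flask, run for 40 min | 40 min |

| run | time / min | intermediate A / % | target / % | substrate / % |
|---|---|---|---|---|
| beta | 4.00 | 19.7 | 0 | 79.9 |
| beta | 8.00 | 32.0 | 0.1 | 66.6 |
| beta | 12.0 | 41.2 | 0.2 | 55.2 |
| beta | 15.0 | 46.0 | 0.7 | 49.9 |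
| beta | 20.0 | 52.2 | 0.2 | 41.3 |
| beta | 25.0 | 57.6 | 0.1 | 35.7 |
| epsilon | 1.33 | 7.8 | 0 | 92.0 |
| epsilon | 2.50 | 13.4 | 0.7 | 87.3 |
| epsilon | 4.00 | 19.4 | 0.3 | 80.2 |
| epsilon | 5.00 | 23.2 | 0 | 75.9 |
| epsilon | 6.00 | 26.7 | 0.3 | 72.7 |
| epsilon | 8.00 | 31.4 | 0.7 | 66.3 |

(standard deviation of a reading: 0.5 percentage points)

- in percentages every species weighs as the substrate in it: one side product counts as two
- the stated concentrations are those of everything mixed, before any reaction; amounts are the same in each set-up
- the numbers in the tables scatter with a standard deviation of 0.5 percentage points
- candidate steps: substrate + partner -> intermediate A; second reagent <-> dormant form; second reagent + intermediate A -> intermediate B; substrate + target -> side product; third reagent + intermediate B -> target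
- the feed brings no volume worth counting
- the earlier runs were made in a closed, stirred flask

1. order of the set-ups by the amount of intermediate A at the outlet or at the end, in percent of the substrate put in, highest first (west / east / north / south)
2. amount of intermediate A at the outlet or at the end, in percent of the substrate put in, west
3. amount of intermediate A at the outlet or at the end, in percent of the substrate put in, east
4. amount of intermediate A at the outlet or at the end, in percent of the substrate put in, north
5. amount of intermediate A at the outlet or at the end, in percent of the substrate put in, south

I turn the settings in order. Doubling third reagent should matter if the substrate step uses it, but it doesn't show in the substrate: at 8.00 min, substrate reads 66.6% in beta and 66.3% in epsilon.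

Time comes next. South's 40 min is 3.54 partner half-lives, and the integrated law, with [partner] falling, leaves 23.2% substrate. Converted substrate isn't all intermediate A, though: the beta balance lacks 6.60% at 25.0 min. Stretching that leak in proportion to time gives 10.6%, so I commit to 66.2% intermediate A in south.

The vessel comes last. East doses substrate over 32.0 min, so what enters stays on average 24.0 min before work-up, shorter than south's 40 min, and I put east below south. West's tank has 40 min on average but reacts at outlet concentrations; as a judgement, not a reckoning, I put it below east. North's tank holds its contents ten times as long as west's on average, which is 35.5 partner half-lives, but the leak runs as long too, so I leave its place open.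

The forecast gives south > north > east > west, with 63% in south, lower than my figure, 53% in east, 54% in north and 45.5% in west, and it calls north against east “nearly a coin flip”.

The flasks give south > east > north > west: 67.2% in south, 56.4% in east, 51.7% in north and 47.5% in west.

    substrate + partner → intermediate A (k = 0.00310 L mol⁻¹ s⁻¹)
    second reagent ⇌ dormant form (K = 5.70, k = 0.00105 s⁻¹)
    second reagent + intermediate A → intermediate B (k = 0.00229 L mol⁻¹ s⁻¹)
    substrate + target → side product (k = 0.00367 L mol⁻¹ s⁻¹)
    third reagent + intermediate B → target (k = 3.92 × 10⁻⁴ L mol⁻¹ s⁻¹)

The neighbour is south with [partner] cut to 0.20 M, or 0.800 equiv to substrate, which makes partner the limiting reagent. The partner half-life stretches to 18.3 min, and the integrated law leaves 44.3% substrate at 40 min; that flask holds 44%. Scaling the leak to the substrate converted gives 48.0% intermediate A, and the neighbour flask holds 48.7%.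

The runs come from a simulation for an exercise; noise was put on by code.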